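**Assumption (notation only):** terpene carbons carry eudesmane numbers C1–C15 and the benzylic carbon is C1′; the target is then (1S,5S,7R,10S,1′S). The SMILES strings are authoritative for stereochemistry.

## Retrosynthetic overview

1. Endgame: both ArCHO groups by double directed ortho-lithiation/DMF, O-demethylation last; C11 carbinol from a C7 ester with MeMgBr; C4=CH2 by Wittig.
2. Key disconnection: ring B (C8–C9, then C5–C6) by a radical [3+3] annulation — tin-ketyl fragmentation of a cyclopropyl ketone, radical allyl transfer, Michael closure.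
3. C10 quaternary centre: sulfoxonium-ylide cyclopropanation of a 3-methyl-4-substituted cyclohexenone, anti to the C1 side chain.
4. C1–C1′ bond and both stereocentres: amine-catalysed Michael addition of 5-oxohexanal to an o-quinone methide; ring A by aldol condensation.
5. Ring order: arene (from resorcinol) → ring A → cyclopropane → ring B.

## Route

**Step 1**
Reactants: 1 resorcinol
Product: 2 1,3-dimethoxybenzene
Conditions: MeI, K2CO3, acetone, reflux
Reagents that add atoms: iodomethane, CI
Why: Williamson O-methylation; the methyl ethers later direct lithiation and are removed in the last step.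

**Step 2**
Reactants: 2 1,3-dimethoxybenzene
Product: 3 3,5-dimethoxyphenol
Conditions: [Ir(OMe)(cod)]2 (cat.), dtbpy, B2pin2, 80 °C; then Oxone, acetone–H2O, rt (one pot)
Reagents that add atoms: Oxone (potassium peroxymonosulfate), [K+].[O-]S(=O)(=O)OO (supplies the phenolic O)
Why: Sterically controlled Ir-catalysed C–H borylation touches only C5 (meta to both OMe), and oxidation of the ArBpin gives the phenol.

**Step 3**
Reactants: 3 3,5-dimethoxyphenol; 4 3-methylbutanal (isovaleraldehyde)
Product: 5 rac-2-(1-hydroxy-3-methylbutyl)-3,5-dimethoxyphenol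
Conditions: PhB(OH)2, EtCO2H (cat.), toluene, reflux (Dean–Stark); then propane-1,3-diol, THF, rt
Reagents that add atoms: none
Why: Nagata ortho-hydroxyalkylation through a 1,3,2-benzodioxaborin is ortho-specific (the two ortho positions are equivalent); the carbinol centre is racemic and is erased in step 5.

**Step 4**
Reactants: 6 1-methylcyclopentene
Product: 7 5-oxohexanal
Conditions: O3, CH2Cl2, −78 °C; then Me2S (used crude)
Reagents that add atoms: ozone, [O-][O+]=O
Why: Ozonolysis with reductive work-up gives the keto-aldehyde that supplies C10, C1, C2, C3, C4 and C5.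

**Step 5**
Reactants: 5 the o-hydroxybenzyl alcohol; 7 5-oxohexanal (3 equiv)
Product: 8 (3S,4S)-5,7-dimethoxy-4-(2-methylpropyl)-3-(3-oxobutyl)-3,4-dihydro-2H-chromen-2-ol (trans; anomer mixture)
Conditions: (R)-α,α-diphenylprolinol TMS ether (20 mol %), PhCO2H (20 mol %), CHCl3, rt
Reagents that add atoms: none
Why: Acid-promoted dehydration of 5 gives the electron-rich o-quinone methide, which is attacked by the aldehyde enamine on the face not shielded by the CPh2OTMS group (enamine Michael/hemiacetalization, formal [4+2]); this sets C1 (S) and, as the trans-3,4-lactol, C1′ (S).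

**Step 6**
Reactants: 8 the lactol
Product: 9 (4R)-4-[(1S)-3-methyl-1-(2,4,6-trimethoxyphenyl)butyl]cyclohex-2-en-1-one
Conditions: KOH, MeOH, 0 °C → rt; then Me2SO4 (same flask)
Reagents that add atoms: dimethyl sulfate, COS(=O)(=O)OC
Why: The phenoxide opens the lactol and intramolecular aldol condensation (methyl-ketone enolate onto the aldehyde, the only pairing that gives a six-membered ring) forms ring A, then the phenoxide is O-methylated; low temperature limits epimerisation of the α-CH (C1).

**Step 7**
Reactants: 9 the enone
Product: 10 (4S)-3-methyl-4-[(1S)-3-methyl-1-(2,4,6-trimethoxyphenyl)butyl]cyclohex-2-en-1-one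
Conditions: Me2CuLi, Et2O/THF, −78 °C; PhSeCl, −78 °C; then H2O2, pyridine, CH2Cl2, 0 °C
Reagents that add atoms: lithium dimethylcuprate, [Li+].C[Cu-]C
Why: Cuprate 1,4-addition, selenenylation of the regiodefined enolate and selenoxide syn-elimination (Reich) put the C14 methyl on C10 and regenerate the enone; the transient sp3 centres are erased and C1 is untouched.

**Step 8**
Reactants: 10 the β-methyl enone
Product: 11 (1S,5S,6S)-6-methyl-5-[(1S)-3-methyl-1-(2,4,6-trimethoxyphenyl)butyl]bicyclo[4.1.0]heptan-2-one
Conditions: Me3S(O)I, NaH, DMSO, rt → 50 °C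
Reagents that add atoms: trimethylsulfoxonium iodide, C[S+](C)(C)=O.[I-]
Why: Corey–Chaykovsky cyclopropanation; the C1 side chain sits pseudo-axial (A1,2 strain with the C10 methyl), so the ylide adds to C10 on the opposite face, fixing the C10 quaternary centre with CH3 cis and the new CH2 (C9) trans to the side chain.

**Step 9**
Reactants: 12 methyl 2-(bromomethyl)acrylate
Product: 13 methyl 2-[(tributylstannyl)methyl]acrylate
Conditions: Bu3SnLi (from Bu3SnH, LDA), CuBr·SMe2, THF, −78 °C
Reagents that add atoms: tributyltin hydride, CCCC[SnH](CCCC)CCCC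
Why: SN2′ substitution of the allylic bromide by the stannylcuprate gives the allyl-transfer reagent.

**Step 10 (key step)**
Reactants: 11 the cyclopropyl ketone; 13 the stannylmethyl acrylate (2 equiv)
Product: 14 methyl (2R,4aS,5S,8aR)-4a-methyl-5-[(1S)-3-methyl-1-(2,4,6-trimethoxyphenyl)butyl]-8-oxodecahydronaphthalene-2-carboxylate (trans-decalone, equatorial ester)
Conditions: AIBN (0.2 equiv, portionwise), PhH, 80 °C; then NaOMe, MeOH, rt
Reagents that add atoms: none beyond 13
Why: Proposed new method: Bu3Sn• adds to the ketone oxygen; the O-stannyl ketyl cleaves the exo C5–C9 cyclopropane bond (the one that overlaps the ketyl SOMO), giving a primary C9 radical and a C4=C5 tin enolate. The radical adds to 13 and β-scission releases Bu3Sn• (chain), forming C8–C9 and leaving a 2-substituted acrylate. NaOMe then closes ring B by 6-endo Michael addition of C5 to C6 (the only enolate that can form a six-membered ring) and equilibrates C5 and C7 to the trans-decalone with equatorial CO2Me; C10 is untouched. Closest known reactions: O-stannyl-ketyl ring-opening/allylation of cyclopropyl ketones and allylstannane radical allyl transfer.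

**Step 11**
Reactants: 14 the keto ester
Product: 15 methyl (2R,4aS,5S,8aS)-4a-methyl-8-methylidene-5-[(1S)-3-methyl-1-(2,4,6-trimethoxyphenyl)butyl]decahydronaphthalene-2-carboxylate
Conditions: Ph3PCH3Br, KHMDS, THF/toluene, 60–80 °C
Reagents that add atoms: methyltriphenylphosphonium bromide, C[P+](c1ccccc1)(c1ccccc1)c1ccccc1.[Br-]
Why: Wittig methylenation is ketone-selective over the ester and installs C15; under the basic conditions any cis-fused ketone equilibrates through C5, so material funnels to the trans-fused alkene.

**Step 12**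
Reactants: 15 the methylidene ester
Product: 16 2-[(2R,4aS,5S,8aS)-4a-methyl-8-methylidene-5-[(1S)-3-methyl-1-(2,4,6-trimethoxyphenyl)butyl]decahydronaphthalen-2-yl]propan-2-ol
Conditions: MeMgBr (5 equiv), THF, 0 °C → rt
Reagents that add atoms: methylmagnesium bromide, C[Mg]Br
Why: Double Grignard addition converts the ester into the tertiary carbinol; the alkene and aryl ethers are inert.

**Step 13**
Reactants: 16 the carbinol
Product: 17 macrocarpal H tri-O-methyl ether (2,4,6-trimethoxy-3,5-diformylaryl)
Conditions: s-BuLi/TMEDA, THF, −78 → −20 °C, then DMF; second s-BuLi/TMEDA–DMF cycle in the same flask; aq. NH4Cl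
Reagents that add atoms: N,N-dimethylformamide, CN(C)C=O
Why: Directed ortho-metalation occurs at the two ring C–H positions, each flanked by two OMe groups; the first formyl is masked in situ as its α-amino alkoxide, and the tertiary alcohol is carried as its alkoxide.

**Step 14**
Reactants: 17 the trimethyl ether
Product: 18 macrocarpal H
Conditions: NaSEt, DMF, 110 °C; then cold 1 M HCl work-up
Reagents that add atoms: none
Why: Thiolate SN2 demethylation is activated by the ortho/para formyl groups (every OMe is ortho to a CHO) and is non-acidic, so the tertiary alcohol and exocyclic alkene survive.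

## Compound list

1 | resorcinol | Oc1cccc(O)c1 | starting material
2 | 1,3-dimethoxybenzene | COc1cccc(OC)c1 | intermediate
3 | 3,5-dimethoxyphenol | COc1cc(O)cc(OC)c1 | intermediate
4 | 3-methylbutanal | CC(C)CC=O | starting material
5 | rac-2-(1-hydroxy-3-methylbutyl)-3,5-dimethoxyphenol | CC(C)CC(O)c1c(O)cc(OC)cc1OC | intermediate
6 | 1-methylcyclopentene | CC1=CCCC1 | starting material
7 | 5-oxohexanal | CC(=O)CCCC=O | intermediate
8 | (3S,4S)-5,7-dimethoxy-4-isobutyl-3-(3-oxobutyl)chroman-2-ol | CC(=O)CC[C@H]1[C@H](CC(C)C)c2c(OC)cc(OC)cc2OC1O | intermediate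
9 | (4R)-4-[(1S)-3-methyl-1-(2,4,6-trimethoxyphenyl)butyl]cyclohex-2-en-1-one | O=C1CC[C@@H]([C@H](CC(C)C)c2c(OC)cc(OC)cc2OC)C=C1 | intermediate
10 | (4S)-3-methyl-4-[(1S)-3-methyl-1-(2,4,6-trimethoxyphenyl)butyl]cyclohex-2-en-1-one | O=C1CC[C@@H]([C@H](CC(C)C)c2c(OC)cc(OC)cc2OC)C(C)=C1 | intermediate
11 | (1S,5S,6S)-6-methyl-5-[(1S)-3-methyl-1-(2,4,6-trimethoxyphenyl)butyl]bicyclo[4.1.0]heptan-2-one | O=C1CC[C@@H]([C@H](CC(C)C)c2c(OC)cc(OC)cc2OC)[C@]2(C)C[C@H]12 | intermediate
12 | methyl 2-(bromomethyl)acrylate | C=C(CBr)C(=O)OC | starting material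
13 | methyl 2-[(tributylstannyl)methyl]acrylate | C=C(C[Sn](CCCC)(CCCC)CCCC)C(=O)OC | intermediate (reagent)
14 | trans-decalone ester (C4 ketone, C7 CO2Me) | O=C1CC[C@@H]([C@H](CC(C)C)c2c(OC)cc(OC)cc2OC)[C@]2(C)CC[C@@H](C(=O)OC)C[C@@H]12 | intermediate
15 | C4-methylidene ester | C=C1CC[C@@H]([C@H](CC(C)C)c2c(OC)cc(OC)cc2OC)[C@]2(C)CC[C@@H](C(=O)OC)C[C@@H]12 | intermediate
16 | 1-[(S)-1-(2,4,6-trimethoxyphenyl)-3-methylbutyl]-β-eudesmol | C=C1CC[C@@H]([C@H](CC(C)C)c2c(OC)cc(OC)cc2OC)[C@]2(C)CC[C@@H](C(C)(C)O)C[C@@H]12 | intermediate
17 | macrocarpal H tri-O-methyl ether | C=C1CC[C@@H]([C@H](CC(C)C)c2c(OC)c(C=O)c(OC)c(C=O)c2OC)[C@]2(C)CC[C@@H](C(C)(C)O)C[C@@H]12 | intermediate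
18 | macrocarpal H | C=C1CC[C@@H]([C@H](CC(C)C)c2c(O)c(C=O)c(O)c(C=O)c2O)[C@]2(C)CC[C@@H](C(C)(C)O)C[C@@H]12 | target

## Step count

Total steps: 14. Longest linear sequence: 12 (steps 1–3, 5–8, 10–14 from resorcinol); steps 4 and 9 are one-step branches.

## Three steps most likely to fail, with fallbacks

1. **Step 10 (radical annulation).** Stannyl-ketyl formation from a dialkyl ketone may be slow, and endo C5–C10 cleavage or [3+2] closure could compete. Fallback: open 11 with TMSI (homo-conjugate addition) to the C9 iodide / C4 silyl enol ether, run a Keck-type radical allylation of the primary iodide with 13, then close ring B by fluoride-triggered Mukaiyama–Michael addition. The radical is then generated by iodine abstraction instead of ketyl fragmentation.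

2. **Step 5 (enamine/o-quinone methide coupling).** The alkyl-substituted quinone methide can tautomerise to the styrene, and the α-branched adduct can epimerise. Fallback: make 10 directly by vinylogous Mukaiyama coupling of the TBS dienol ether of 3-methylcyclohex-2-enone with a planar-chiral (η6-arene)Cr(CO)3-stabilised benzylic cation derived from the trimethoxyaryl carbinol (auxiliary control instead of amine catalysis).

3. **Step 8 (cyclopropanation of a hindered β,β-disubstituted enone).** Fallback: Cu-catalysed conjugate addition of (iPrO)Me2SiCH2MgCl to 10 (anti to the side chain), Tamao oxidation and iodination to the C10–CH2I ketone, then radical allyl transfer from 13 to the iodide and base-mediated Michael closure. This avoids the cyclopropane altogether.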